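In a one-step world E simply becomes Q, and the share of G in G plus Q, a selectivity, stays at nothing. The real flask and its runs are these:

| setting | Tuesday's | Thursday's | Friday's | flask |
|---|---|---|---|---|
| E | 0.010 M | 0.010 M | 0.020 M | 0.010 M |
| J | 5 mM | 5 mM | 5 mM | 5.00 mM |
| X | 1.4 mM | 2.2 mM | 1 mM | 1.00 mM |
| remark | run made earlier | run made earlier | run made earlier |  |
| time |  |  |  | 1.0 h |

- Tuesday's (time / min: G / %, Q / %): 8.00: 22, 50; 20.0: 24, 62; 40.0: 24, 65; 60.0: 28, 63
- Thursday's (time / min: G / %, Q / %): 5.00: 25, 35; 12.0: 24, 51; 25.0: 26, 56; 60.0: 26, 60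
- Friday's (time / min: G / %, Q / %): 15.0: 18, 73; 30.0: 18, 75; 50.0: 17, 74; 60.0: 17, 75

(scatter of a reading: 2 percentage points)

- share of G in G plus Q at 3.0 s
- share of G in G plus Q at 1.0 h



Now build the flask up. Add a step that turns each J into G, and the share becomes charged [J] over charged [E] plus [J], which is 33.3% here. Next comes X, and here you work with what is left. Each run's last reading leaves 1.35 mM outside G and Q in Tuesday's run (X 1.4 mM), 2.10 mM in Thursday's (X 2.2 mM) and 2.00 mM in Friday's (X 1 mM), so this step is rough. I let X remove its own amount from the charge, and the share rises to 35.7%.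

The rest goes into one number. The last two readings of each run give 0.780 in Tuesday's run, 0.780 in Thursday's and 0.850 in Friday's. Their mean, 0.803, a reading that carries the scatter of those runs, is g, the G standing at the end per J charged. The share is then g[J] over [E] plus [J] minus [X], all as charged, and my reckoning for 1.0 h is 28.7%. For 3.0 s I have no number, because Thursday's first reading comes at 5.00 min, far later than 3.0 s, and that run's share there reads 41.7%.

The forecast gave 85% (45% to 99%) at 3.0 s and 25% (22% to 28%) at 1.0 h, lower than my 28.7%, noting that “G's rise is unresolved”.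

The flask gives 70.4% at 3.0 s and 27.5% at 1.0 h.

    D → L (k = 0.0140 s⁻¹)
    E → Q (k = 0.00320 s⁻¹)
    E + X → Z (k = 6.30 L mol⁻¹ s⁻¹)
    E ⇌ J (K = 0.0450, k = 3.90 × 10⁻⁴ s⁻¹)
    J ⇌ D (K = 0.160, k = 0.0180 s⁻¹)
    J → G (k = 0.0160 s⁻¹)

This flask ends with G at 24.8% of the charge, which is 0.744 per J charged, where the runs read 0.803. Now take the neighbouring flask with 0.0030 M of J, everything else as in the recipe. The same reckoning, with g unchanged, gives a share of 20.1% and G at 18.5% of its charge. That neighbouring flask ends with G at 19.0% and a share of 21.2%.

(Readings and results stem from a simulated flask for an exercise, and the scatter is random.)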